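**Plan**

- Retrosynthesis: both benzyl groups are put back, ring A (the 2,4-dihydroxy-6-pentylbenzoyl ring) is taken down to its cyclohexane-2,4-dione, and that ring is cut at C1–C6 and C3–C4.
- This works because the ester carbon with C1, C2 and C3 of ring A is an acetoacetyl unit, and C4, C5 and C6 with the pentyl chain are an oct-2-enoyl unit. The hindered depside ester can therefore be made first, as a plain acetoacetate of the ring B phenol.
- Forward: 5-propylresorcinol is carboxylated and protected to the ring B phenol (ring B is the 4-carboxy-3-hydroxy-5-propylphenyl ring), then acetoacetylated. Oct-2-enoic acid is made into its phenyl ester.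
- Ring A is then built in one flask by Michael addition and Claisen closure, aromatised with CuBr2, and hydrogenolysis frees the phenol and the acid.
- Stereochemistry: the target is achiral. The two centres of the dione (racemic, trans by equilibration) disappear on aromatisation.

Key step: step 8

Remark: dione 14 is written as the triketo form although it should exist largely as an enol, and its trans arrangement at C1/C6 is taken as the equilibrium one because C1 epimerises readily.

**Route**

Step 1
Reactants: 1 5-propylbenzene-1,3-diol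
Product: 2 2,4-dihydroxy-6-propylbenzoic acid
Conditions: MeOMgOCO2Me (2 M in DMF, excess), 120 °C, N2; then cold 2 M HCl
Reagents that add atoms: methylmagnesium carbonate, COC(=O)O[Mg]OC
Why: Kolbe–Schmitt-type carboxylation in which the magnesium phenoxide chelate delivers CO2 to the ring carbon ortho to one hydroxyl and para to the other, the position carboxylated in 5-alkylresorcinols, with the acid held as its magnesium salicylate chelate until cold acidification.

Step 2
Reactants: 2 2,4-dihydroxy-6-propylbenzoic acid
Product: 3 benzyl 2,4-dihydroxy-6-propylbenzoate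
Conditions: BnBr (1.05 equiv), KHCO3 (1.2 equiv), DMF, rt to 40 °C
Reagents that add atoms: benzyl bromide, BrCc1ccccc1
Why: Chemoselective SN2 O-alkylation of the carboxylate, since hydrogencarbonate ionises only the acid and leaves both phenols unalkylated.

Step 3
Reactants: 3 benzyl 2,4-dihydroxy-6-propylbenzoate
Product: 4 benzyl 2-hydroxy-4-(methoxymethoxy)-6-propylbenzoate
Conditions: MOMCl (1.1 equiv), i-Pr2NEt (1.5 equiv), CH2Cl2, 0 °C to rt
Reagents that add atoms: chloromethyl methyl ether, COCCl
Why: Selective O-alkylation (acetal formation) at the free 4-hydroxyl, because the 2-hydroxyl is held in a hydrogen bond to the ester carbonyl and is far less nucleophilic under amine base.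

Step 4
Reactants: 4 benzyl 2-hydroxy-4-(methoxymethoxy)-6-propylbenzoate
Product: 5 benzyl 2-(benzyloxy)-4-(methoxymethoxy)-6-propylbenzoate
Conditions: BnBr (1.5 equiv), K2CO3 (2 equiv), DMF, 60 °C
Reagents that add atoms: benzyl bromide, BrCc1ccccc1
Why: Williamson ether synthesis in which carbonate in warm DMF breaks the chelate and the phenoxide is benzylated, the MOM acetal and the hindered benzyl ester being stable to base.

Step 5
Reactants: 5 benzyl 2-(benzyloxy)-4-(methoxymethoxy)-6-propylbenzoate
Product: 6 benzyl 2-(benzyloxy)-4-hydroxy-6-propylbenzoate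
Conditions: conc. HCl (cat.), MeOH/THF, 45 °C
Reagents that add atoms: none
Why: Acid-catalysed acetal exchange with methanol removes the MOM group, while the benzyl ether is acid-stable and the 2,6-disubstituted benzyl ester is too hindered for acid-catalysed transesterification.

Step 6
Reactants: 6 benzyl 2-(benzyloxy)-4-hydroxy-6-propylbenzoate; 7 2,2,6-trimethyl-4H-1,3-dioxin-4-one
Product: 9 benzyl 2-(benzyloxy)-4-[(3-oxobutanoyl)oxy]-6-propylbenzoate, via acetylketene 8 (not isolated)
Conditions: 7 (1.5 equiv), toluene, reflux, acetone distilled off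
Reagents that add atoms: none
Why: Thermal retro-hetero-Diels–Alder cleavage of the dioxinone releases acetylketene, which the phenol traps by O–H addition, an acetoacetylation under neutral conditions that exposes neither the benzyl ester nor the new active methylene to base.

Step 7
Reactants: 10 (E)-oct-2-enoic acid
Product: 12 phenyl (E)-oct-2-enoate, via (E)-oct-2-enoyl chloride 11 (not isolated)
Conditions: (COCl)2 (1.2 equiv), DMF (cat.), CH2Cl2, 0 °C to rt; then PhOH (1.05 equiv), pyridine (1.5 equiv), CH2Cl2, 0 °C
Reagents that add atoms: phenol, Oc1ccccc1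
Why: Acyl chloride formation under DMF catalysis followed by acylation of phenol, with the weak base pyridine at 0 °C avoiding vinylketene formation so that the E double bond should stay conjugated.

Step 8
Reactants: 9 benzyl 2-(benzyloxy)-4-[(3-oxobutanoyl)oxy]-6-propylbenzoate; 12 phenyl (E)-oct-2-enoate
Product: 14 3-(benzyloxy)-4-[(benzyloxy)carbonyl]-5-propylphenyl (1S*,6R*)-2,4-dioxo-6-pentylcyclohexane-1-carboxylate (trans racemate), via acyclic Michael adduct 13 (not isolated)
Conditions: t-BuOK (1.05 equiv, 1 M in THF), THF, 0 °C; then 12 (1.1 equiv), 0 to 45 °C; then cold 1 M HCl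
Reagents that add atoms: none
Why: Proposed new method: the potassium enolate of 9 should add through carbon to the β-carbon of 12 (ring A C1–C6 bond) to give 13, and after proton transfer the methyl ketone enolate should attack the phenyl ester and expel phenoxide (ring A C3–C4 bond); the closest known reaction is the base-mediated Michael–Dieckmann annulation of alkyl acetoacetates with alk-2-enoates to 6-alkyl-2,4-dioxocyclohexane-1-carboxylates, here carried over to an aryl acetoacetate. The six-membered ring closes by a 6-(enolendo)-exo-trig Claisen condensation, a mode classed as favoured by the ring-closure rules for enolates. C6 is created without any chiral influence, so 14 is racemic, and C1 lies between a ketone and an ester and should equilibrate to the trans arrangement with both substituents equatorial; both centres are lost again in step 9. The step needs C- rather than O-acylation and an untouched ring B aryl ester: an enol lactone from O-attack should be reopened by phenoxide and drain to the trione enolate (pKa about 5), the thermodynamic sink. One equivalent of a hindered base keeps the aryl ester masked as its β-keto ester enolate until closure, every phenoxide set free is protonated by the acidic product, and a second deprotonation at C1 that could expel the ring B aryloxide as a ketene is avoided.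

Step 9
Reactants: 14 3-(benzyloxy)-4-[(benzyloxy)carbonyl]-5-propylphenyl (1S*,6R*)-2,4-dioxo-6-pentylcyclohexane-1-carboxylate
Product: 16 3-(benzyloxy)-4-[(benzyloxy)carbonyl]-5-propylphenyl 2,4-dihydroxy-6-pentylbenzoate, via 3-bromo dione 15 (not isolated)
Conditions: CuBr2 (2.1 equiv), MeCN, rt to 60 °C
Reagents that add atoms: none
Why: Halogenative aromatisation in which CuBr2 brominates the enolised 1,3-dione at C3 and loss of HBr with tautomerisation gives the resorcinol, as known for 6-alkyl-2,4-dioxocyclohexane-1-carboxylates; no nucleophile is present to cleave the aryl ester, and any benzyl group lost to HBr would be removed in step 10 anyway.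

Step 10
Reactants: 16 3-(benzyloxy)-4-[(benzyloxy)carbonyl]-5-propylphenyl 2,4-dihydroxy-6-pentylbenzoate
Product: 17 4-[(2,4-dihydroxy-6-pentylbenzoyl)oxy]-2-hydroxy-6-propylbenzoic acid (CNP0324314.0)
Conditions: H2 (1 atm), 10% Pd/C, EtOAc, rt
Reagents that add atoms: none
Why: Catalytic hydrogenolysis of the benzyl ether and benzyl ester C–O bonds under neutral conditions, which leave the aryl ester and the free phenols untouched, the standard unmasking of depsides.

**Compound list**

1 | 5-propylbenzene-1,3-diol (divarinol) | CCCc1cc(O)cc(O)c1 | starting material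
2 | 2,4-dihydroxy-6-propylbenzoic acid | CCCc1cc(O)cc(O)c1C(=O)O | intermediate
3 | benzyl 2,4-dihydroxy-6-propylbenzoate | CCCc1cc(O)cc(O)c1C(=O)OCc1ccccc1 | intermediate
4 | benzyl 2-hydroxy-4-(methoxymethoxy)-6-propylbenzoate | CCCc1cc(OCOC)cc(O)c1C(=O)OCc1ccccc1 | intermediate
5 | benzyl 2-(benzyloxy)-4-(methoxymethoxy)-6-propylbenzoate | CCCc1cc(OCOC)cc(OCc2ccccc2)c1C(=O)OCc1ccccc1 | intermediate
6 | benzyl 2-(benzyloxy)-4-hydroxy-6-propylbenzoate | CCCc1cc(O)cc(OCc2ccccc2)c1C(=O)OCc1ccccc1 | intermediate
7 | 2,2,6-trimethyl-4H-1,3-dioxin-4-one | CC1=CC(=O)OC(C)(C)O1 | starting material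
8 | acetylketene (3-oxobut-1-en-1-one), not isolated | CC(=O)C=C=O | intermediate
9 | benzyl 2-(benzyloxy)-4-[(3-oxobutanoyl)oxy]-6-propylbenzoate | CCCc1cc(OC(=O)CC(C)=O)cc(OCc2ccccc2)c1C(=O)OCc1ccccc1 | intermediate
10 | (E)-oct-2-enoic acid | CCCCC/C=C/C(=O)O | starting material
11 | (E)-oct-2-enoyl chloride, not isolated | CCCCC/C=C/C(=O)Cl | intermediate
12 | phenyl (E)-oct-2-enoate | CCCCC/C=C/C(=O)Oc1ccccc1 | intermediate
13 | 1-{3-(benzyloxy)-4-[(benzyloxy)carbonyl]-5-propylphenyl} 5-phenyl 2-acetyl-3-pentylpentanedioate (acyclic Michael adduct, mixture of diastereomers, not isolated) | CCCCCC(CC(=O)Oc1ccccc1)C(C(C)=O)C(=O)Oc1cc(OCc2ccccc2)c(C(=O)OCc2ccccc2)c(CCC)c1 | intermediate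
14 | 3-(benzyloxy)-4-[(benzyloxy)carbonyl]-5-propylphenyl (1S*,6R*)-2,4-dioxo-6-pentylcyclohexane-1-carboxylate (trans, racemic, the 1S,6R enantiomer drawn) | CCCCC[C@@H]1CC(=O)CC(=O)[C@H]1C(=O)Oc1cc(OCc2ccccc2)c(C(=O)OCc2ccccc2)c(CCC)c1 | intermediate
15 | 3-(benzyloxy)-4-[(benzyloxy)carbonyl]-5-propylphenyl 3-bromo-2,4-dioxo-6-pentylcyclohexane-1-carboxylate (trans at C1/C6, racemic, epimers at C3, not isolated) | CCCCC[C@@H]1CC(=O)C(Br)C(=O)[C@H]1C(=O)Oc1cc(OCc2ccccc2)c(C(=O)OCc2ccccc2)c(CCC)c1 | intermediate
16 | 3-(benzyloxy)-4-[(benzyloxy)carbonyl]-5-propylphenyl 2,4-dihydroxy-6-pentylbenzoate | CCCCCc1cc(O)cc(O)c1C(=O)Oc1cc(OCc2ccccc2)c(C(=O)OCc2ccccc2)c(CCC)c1 | intermediate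
17 | 4-[(2,4-dihydroxy-6-pentylbenzoyl)oxy]-2-hydroxy-6-propylbenzoic acid (CNP0324314.0) | CCCCCc1cc(O)cc(O)c1C(=O)Oc1cc(O)c(C(=O)O)c(CCC)c1 | target

**Step count and risks**

Total step count: 10. Longest linear sequence: 9 (steps 1 to 6 and 8 to 10); step 7 is a one-step side branch.

Steps most likely to fail:

1. Step 8. The annulation could fail in three ways: the enolate of 9 may shed the ring B aryloxide through acylketene formation, O-acylation may give an enol lactone that does not drain to the carbocycle, or the liberated phenoxide may exchange with the aryl ester. In that case ring A would be brought in already aromatic by the established depside esterification, setting out from phenol 6. Commercial 5-pentylbenzene-1,3-diol (olivetol) would be formylated (POCl3, DMF; Vilsmeier–Haack) to 2,4-dihydroxy-6-pentylbenzaldehyde F1. Benzylation (BnBr, K2CO3, DMF) would give 2,4-bis(benzyloxy)-6-pentylbenzaldehyde F2, and Pinnick oxidation (NaClO2, NaH2PO4, 2-methylbut-2-ene) would give 2,4-bis(benzyloxy)-6-pentylbenzoic acid F3. This acid and 6 would be joined through the mixed anhydride with trifluoroacetic anhydride in toluene to give 3-(benzyloxy)-4-[(benzyloxy)carbonyl]-5-propylphenyl 2,4-bis(benzyloxy)-6-pentylbenzoate F4. Hydrogenolysis of all four benzyl groups (H2, 10% Pd/C, EtOAc) would come back to the route at target 17.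

2. Step 9. Over-bromination of the electron-rich resorcinol ring, or acid-promoted loss of benzyl groups, could prevent a clean single dehydrogenation. The fallback is exhaustive bromination followed by reductive debromination. From 14, Br2 (3 equiv) with NaOAc in AcOH should aromatise and brominate ring A in one operation to 3-(benzyloxy)-4-[(benzyloxy)carbonyl]-5-propylphenyl 3,5-dibromo-2,4-dihydroxy-6-pentylbenzoate F5. Hydrogenation over 10% Pd/C with NaOAc in EtOAc/EtOH should then remove both bromine atoms together with both benzyl groups, coming back to the route at target 17.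

3. Step 1. Carboxylation could go at the ring carbon between the two hydroxyls, or be reversed by decarboxylation during work-up. The carboxyl carbon would then be introduced as an aldehyde. From 1, Vilsmeier–Haack formylation (POCl3, DMF) should give 2,4-dihydroxy-6-propylbenzaldehyde F6. Selective alkylation of the free 4-hydroxyl (MOMCl, i-Pr2NEt) would give 2-hydroxy-4-(methoxymethoxy)-6-propylbenzaldehyde F7, and benzylation (BnBr, K2CO3, DMF) would give 2-(benzyloxy)-4-(methoxymethoxy)-6-propylbenzaldehyde F8. Pinnick oxidation would give 2-(benzyloxy)-4-(methoxymethoxy)-6-propylbenzoic acid F9, and benzylation of the carboxylate (BnBr, KHCO3, DMF) rejoins the route at 5.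

**Further compounds**

F1 | step 8 | 2,4-dihydroxy-6-pentylbenzaldehyde | CCCCCc1cc(O)cc(O)c1C=O
F2 | step 8 | 2,4-bis(benzyloxy)-6-pentylbenzaldehyde | CCCCCc1cc(OCc2ccccc2)cc(OCc2ccccc2)c1C=O
F3 | step 8 | 2,4-bis(benzyloxy)-6-pentylbenzoic acid | CCCCCc1cc(OCc2ccccc2)cc(OCc2ccccc2)c1C(=O)O
F4 | step 8 | 3-(benzyloxy)-4-[(benzyloxy)carbonyl]-5-propylphenyl 2,4-bis(benzyloxy)-6-pentylbenzoate | CCCCCc1cc(OCc2ccccc2)cc(OCc2ccccc2)c1C(=O)Oc1cc(OCc2ccccc2)c(C(=O)OCc2ccccc2)c(CCC)c1
F5 | step 9 | 3-(benzyloxy)-4-[(benzyloxy)carbonyl]-5-propylphenyl 3,5-dibromo-2,4-dihydroxy-6-pentylbenzoate | CCCCCc1c(Br)c(O)c(Br)c(O)c1C(=O)Oc1cc(OCc2ccccc2)c(C(=O)OCc2ccccc2)c(CCC)c1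
F6 | step 1 | 2,4-dihydroxy-6-propylbenzaldehyde | CCCc1cc(O)cc(O)c1C=O
F7 | step 1 | 2-hydroxy-4-(methoxymethoxy)-6-propylbenzaldehyde | CCCc1cc(OCOC)cc(O)c1C=O
F8 | step 1 | 2-(benzyloxy)-4-(methoxymethoxy)-6-propylbenzaldehyde | CCCc1cc(OCOC)cc(OCc2ccccc2)c1C=O
F9 | step 1 | 2-(benzyloxy)-4-(methoxymethoxy)-6-propylbenzoic acid | CCCc1cc(OCOC)cc(OCc2ccccc2)c1C(=O)O
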